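## Structural features

The target is a germacrane: one ten-membered carbocycle carrying an E trisubstituted alkene (C1=C10, methyl on C10), a cis-fused trisubstituted epoxide (C4–C5, methyl on the quaternary C4), a cinnamate on O6, an isopropyl group on C7 and a free secondary hydroxyl on C8. Five stereocentres stand in an unbroken row, C4–C5–C6–C7–C8 (4S,5R,6S,7R,8R). The epoxide oxygen and O6 are threo (on opposite faces in the flat ring drawing), O6 and the isopropyl group are syn in the zigzag sense, and O6 and O8 are 1,3-anti. The fragile elements are the epoxide (it faces the C1=C10 alkene across the ring and cyclises transannularly under acid), the strained E-cyclodecene, and the reducible, base-sensitive cinnamate. At the ketone stage there is also a β-oxygenated, α-branched, β,γ-unsaturated ketone that can epimerise at C7, eliminate O6 or move its alkene into conjugation. The real difficulty is threefold: closing a ten-membered ring with a defined E alkene, telling O6 from O8, and placing the epoxide oxygen on the correct face without touching C1=C10. The key step exploits the array C8(O)–C9H2–C10(CH3)=C1. A ketone with a β,γ E alkene is what remains when two carbons (C9, C10) are inserted beside the carbonyl of an eight-membered ketone, and that eight-membered ring (C8, C1–C7) already holds C6, C7 and the Z C4=C5 alkene that becomes the cis epoxide.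

## Logic of the disconnections

29 ⇒ 26 + 27. The acyl–O6 bond and the C8–H bond are cut together (Evans–Tishchenko transform). This is the only cut that removes the ester and the C8 carbinol at once while solving the O6/O8 differentiation by construction. It reduces the target to a β-hydroxy ketone and an aldehyde. The forward step must transfer hydride from an O6-bound hemiacetal to the C8 face cis to O6, and must leave the epoxide intact.

26 ⇒ 25. Both C–O bonds of the oxirane are cut. C6–OH is allylic to C4=C5 and to no other alkene, so a hydroxyl-bound metal peroxide can find this alkene alone. Two stereocentres (C4, C5) disappear. The forward step must ignore the strained C1=C10 and deliver oxygen to the face that ends anti to O6 in the flat ring drawing (threo). That calls for a template tolerating a wide O–C6–C5=C4 angle; a vanadium template, which needs a small angle and favours the cis epoxy alcohol in medium-ring Z-allylic alcohols, is therefore not used.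

25 ⇒ 24 ⇒ 22 ⇒ 21. The O6–H bond is traced back to O6–Si, C9–H to C9–CO2-allyl, and C8=O to C8–N. No skeletal simplification results, but the ketone is mapped onto the push–pull dienamine ester that a two-carbon ring enlargement delivers. The demands are:
- the C9 carboxyl must leave without heat or base, hence an allyl ester and zerovalent palladium;
- the silyl ether must stay until the ester is gone, so that O6 cannot lactonise onto it;
- the hydrolysis must protonate C9 and not C1, so that C1=C10 stays E and out of conjugation.

21 ⇒ 15 + 18 (through 20 and 19). C1–C10 and C8–C9 are cut. The ten-membered ring is traced to a cyclobutene fused to an eight-membered ring, and that to an enamine and an ynoate. The gain is the largest of the route: a medium-ring closure is replaced by a ring expansion, and the E alkene, the C10 methyl and the C8 oxygen all come from the two partners. The forward step needs enamine regiochemistry toward C1, attack at the methyl-bearing alkyne carbon, and outward rotation of the amino group during conrotatory opening.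

18 ⇒ 16 + 17. The ester C–O bond is cut, leading to two commercial liquids. The only demand is an esterification that does not isomerise the ynoate.

15 ⇒ 13 + 14. The C8–N bond is cut, returning the enamine to its ketone. The forward condensation must place the double bond toward C1 and must not equilibrate through C7, which would epimerise C7 or expel O6.

13 ⇒ 12. The C4=C5 bond is cut (ring-closing metathesis transform). The ring can only hold the Z alkene, so the geometry needed for the cis epoxide is guaranteed. The precursor is an acyclic diene. The forward step must close an eight-membered ring onto a 1,1-disubstituted alkene faster than it oligomerises.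

12 ⇒ 8 + 10 (10 from 9). The C8–C1 bond is cut, giving an N-methoxy-N-methyl amide and a C6 Grignard reagent. The forward step must stop at the ketone and leave C7 alone.

8 ⇒ 7 ⇒ 6. The O6–Si bond and the C8–N(OMe)Me bond are traced back to the free aldol imide. The amide exchange is placed before silylation, because the free C6 hydroxyl (as its aluminium alkoxide) steers the amide nucleophile to the exocyclic carbonyl of this α-branched imide.

6 ⇒ 3 + 4 (through 5). The C6–C7 bond is cut (auxiliary aldol transform). Both stereocentres that control everything later are set here, syn and in absolute terms. The forward step needs a Z boron enolate and a closed chair transition state.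

3 ⇒ 1 + 2. The N–acyl bond is cut, giving the commercial auxiliary and acid chloride.

## Other disconnections considered

Alternative 1: C4–C5 and C1–C10 are cut in the [2+2] sense. Irradiation of enone A1 with cyclobutene ester A2 should give the cis-anti-cis photoadduct A3; thermal cleavage of its bicyclo[2.2.0]hexane unit (C1–C4 and C5–C10) would then unveil the cyclodecadiene A4.
- In favour: two C–C bonds and, after cycloreversion, the ten-membered ring arise in two operations. O6 and O8 are differentiated from the start (ketone at C6, silyl ether at C8), which is the equal of the chosen plan's solution and needs no special reaction.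
- Against: a stereoretentive cleavage of the cis-anti-cis skeleton would place C3 and C6 trans on C4=C5 (as drawn in A4). The cis-fused epoxide of the target needs them cis, so the geometry would have to be corrected or come from a different adduct. The thermolysis temperature invites Cope rearrangement of the 1,5-diene. C15 arrives as an ester and must be reduced to a methyl group. Enantiopure A1 needs its own synthesis, and the facial course of the photoaddition relative to C7/C8 is not assured.
- Comparison: the chosen plan sets the C4=C5 geometry unambiguously (ring-enforced Z in 13), runs below Cope temperatures, and brings C15 in at the right oxidation level. Alternative 1 is shorter to the ring but longer overall.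

Alternative 2: C6–C7 is cut. A divalent samarium reductant would convert the C7 bromide of A5 into the C7–C8 samarium enolate, which adds to the epoxy aldehyde and closes the ring to A6, a compound identical with 26.
- In favour: the epoxide is installed on an acyclic Z-allylic alcohol by reagent-controlled Sharpless epoxidation, so its configuration does not depend on ring conformation and C1=C10 cannot compete. On this point Alternative 2 is better than step 13 of the chosen plan. It also converges on the same last step.
- Against: the ring closure and two stereocentres (C6, C7) are entrusted to one ten-membered aldol cyclisation whose facial course at both partners is uncertain. The α,β-epoxy aldehyde is itself open to single-electron reduction and epoxide fragmentation in competition with C–Br reduction. Bromination must find C7 and not C9 of a β,γ-unsaturated ketone. High dilution is needed.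
- Comparison: the chosen plan sets C6/C7 acyclically with an auxiliary and forms the ring by expansion, not by closure, at the price of a substrate-controlled epoxidation. Step counts should be similar.

Key step: step 9

Remark on the chemistry (numbering): ten-membered compounds and their precursors are described with germacrane locants (C1=C10, C4–C5, O6, isopropyl on C7, C8–O, C9).

Remark on the chemistry (assumption): the ester alkyl group of the ynoate is a spectator in the ring enlargement. The allyl ester is used so that the C9 carboxyl can leave at room temperature, and it is prepared in step 8 because a reliable commercial supply is not assumed.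

## Route

Step 1
Reactants: 1 (4S)-4-benzyl-1,3-oxazolidin-2-one; 2 3-methylbutanoyl chloride
Product: 3 (4S)-4-benzyl-3-(3-methylbutanoyl)-1,3-oxazolidin-2-one
Conditions: Et3N, DMAP (cat.), CH2Cl2, 0 °C → rt
Reagents that add atoms: none
Why: N-acylation of the oxazolidinone by the acid chloride with DMAP acyl transfer; no stereocentre is touched.

Step 2
Reactants: 3 (4S)-4-benzyl-3-(3-methylbutanoyl)-1,3-oxazolidin-2-one; 4 acrolein
Product: 6 (4S)-4-benzyl-3-[(2S,3R)-3-hydroxy-2-(propan-2-yl)pent-4-enoyl]-1,3-oxazolidin-2-one, via boron enolate 5 (not isolated)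
Conditions: Bu2BOTf, iPr2NEt, CH2Cl2, 0 °C; 4, −78 → 0 °C; then pH 7 buffer, MeOH, 30% H2O2, 0 °C
Reagents that add atoms: none
Why: Evans syn-aldol; soft enolisation should give the Z boron enolate 5, which reacts through a closed Zimmerman–Traxler chair with the auxiliary carbonyl turned away and the benzyl group blocking one enolate face, so C6 and C7 (germacrane locants) are set syn and in the (2S,3R) absolute sense.

Step 3
Reactants: 6 (4S)-4-benzyl-3-[(2S,3R)-3-hydroxy-2-(propan-2-yl)pent-4-enoyl]-1,3-oxazolidin-2-one
Product: 7 (2S,3R)-3-hydroxy-N-methoxy-N-methyl-2-(propan-2-yl)pent-4-enamide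
Conditions: MeNH(OMe)·HCl, AlMe3, CH2Cl2, −20 → 0 °C; then 1 M aq. HCl, 0 °C
Reagents that add atoms: N,O-dimethylhydroxylamine hydrochloride, CNOC.Cl
Why: Aluminium amide transamination (Weinreb amide formation); the free C6 hydroxyl becomes an aluminium alkoxide that steers the amide to the exocyclic carbonyl of this α-branched imide, which is why the exchange precedes silylation; the auxiliary is released for recovery.

Step 4
Reactants: 7 (2S,3R)-3-hydroxy-N-methoxy-N-methyl-2-(propan-2-yl)pent-4-enamide
Product: 8 (2S,3R)-3-[(tert-butyldimethylsilyl)oxy]-N-methoxy-N-methyl-2-(propan-2-yl)pent-4-enamide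
Conditions: TBSOTf, 2,6-lutidine, CH2Cl2, −78 → 0 °C
Reagents that add atoms: tert-butyldimethylsilyl trifluoromethanesulfonate, CC(C)(C)[Si](C)(C)OS(=O)(=O)C(F)(F)F
Why: Silylation of a hindered secondary allylic alcohol with the silyl triflate; the TBS ether should survive the Grignard reagent, metathesis, enamine chemistry and buffered acid, and is removable later with fluoride.

Step 5
Reactants: 8 (2S,3R)-3-[(tert-butyldimethylsilyl)oxy]-N-methoxy-N-methyl-2-(propan-2-yl)pent-4-enamide; 9 5-bromo-2-methylpent-1-ene
Product: 12 (3R,4S)-3-[(tert-butyldimethylsilyl)oxy]-9-methyl-4-(propan-2-yl)deca-1,9-dien-5-one, via Grignard reagent 10 (not isolated), via magnesium chelate 11 (not isolated)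
Conditions: Mg, I2 (cat.), THF, rt → 40 °C; 8, THF, 0 °C → rt; then sat. aq. NH4Cl
Reagents that add atoms: none
Why: Weinreb ketone synthesis forming C8–C1; the five-membered N,O-chelate 11 should persist until the quench, which prevents over-addition and keeps C7 from enolising while base is present.

Step 6
Reactants: 12 (3R,4S)-3-[(tert-butyldimethylsilyl)oxy]-9-methyl-4-(propan-2-yl)deca-1,9-dien-5-one
Product: 13 (2S,3R,4Z)-3-[(tert-butyldimethylsilyl)oxy]-5-methyl-2-(propan-2-yl)cyclooct-4-en-1-one
Conditions: second-generation Grubbs catalyst RuCl2(=CHPh)(H2IMes)(PCy3) (10 mol %), CH2Cl2 (0.002 M), 40 °C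
Reagents that add atoms: none
Why: Ring-closing metathesis; the catalyst should load at the monosubstituted vinyl group and close onto the 1,1-disubstituted alkene with loss of ethene, the eight-membered ring can only hold the Z alkene (C3 cis to C6), and high dilution plus the vicinal isopropyl/silyloxy branching favour closure over oligomerisation.

Step 7
Reactants: 13 (2S,3R,4Z)-3-[(tert-butyldimethylsilyl)oxy]-5-methyl-2-(propan-2-yl)cyclooct-4-en-1-one; 14 pyrrolidine
Product: 15 1-[(1E,5Z,7R,8R)-7-[(tert-butyldimethylsilyl)oxy]-5-methyl-8-(propan-2-yl)cycloocta-1,5-dien-1-yl]pyrrolidine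
Conditions: 14 (6 equiv), TiCl4 (0.55 equiv), toluene, 0 °C → rt; filtration under argon, used crude
Reagents that add atoms: none
Why: TiCl4-mediated enamine condensation suited to hindered ketones; allylic strain between the pyrrolidine ring and the C7 substituents should place the double bond toward C1, and the short, cold, irreversible dehydration limits iminium–enamine equilibration through C7.

Step 8
Reactants: 16 but-2-ynoic acid; 17 prop-2-en-1-ol
Product: 18 prop-2-en-1-yl but-2-ynoate
Conditions: DCC, DMAP (cat.), CH2Cl2, 0 °C → rt
Reagents that add atoms: none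
Why: Steglich esterification under neutral conditions that do not isomerise the ynoate; the allyl group is chosen so that the carboxyl can later be removed with zerovalent palladium at room temperature.

Step 9
Reactants: 15 1-[(1E,5Z,7R,8R)-7-[(tert-butyldimethylsilyl)oxy]-5-methyl-8-(propan-2-yl)cycloocta-1,5-dien-1-yl]pyrrolidine; 18 prop-2-en-1-yl but-2-ynoate
Product: 21 prop-2-en-1-yl (1(10)E,4Z,8Z,6R,7R)-6-[(tert-butyldimethylsilyl)oxy]-4,10-dimethyl-7-(propan-2-yl)-8-(pyrrolidin-1-yl)cyclodeca-1(10),4,8-triene-9-carboxylate, via zwitterion 19 (not isolated), via aminocyclobutene 20 (not isolated)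
Conditions: 18 (3 equiv), toluene (1 M), 80–100 °C, argon
Reagents that add atoms: none
Why: The enamine β-carbon C1 adds to the methyl-bearing alkyne carbon of 18 (C1–C10) to give the iminium–allenolate zwitterion 19, whose ester-bearing carbon C9 collapses onto the iminium carbon C8 (C8–C9) to give the cis-fused aminocyclobutene 20. The four-membered ring is thus closed from two components by a stepwise polar [2+2] (ionic 4-exo-trig collapse), and the ten-membered ring arises from it by thermal conrotatory four-electron electrocyclic opening across C1–C8, that is by expansion of the eight-membered ring and not by end-to-end cyclisation. The closest known reaction type is the two-carbon ring enlargement of cyclic ketone enamines with acetylenic esters. No lasting stereocentre is formed: C1 and C8 of 20 return to sp2, and C6 and C7 are spectators. Regiochemistry of the enamine (toward C1) is fixed in 15 by the branched C7, and attack at the β-carbon of the ynoate follows from its polarisation. Alkene geometry rests on torquoselectivity: the amino donor on C8 rotates outward, which turns C7 inward at C8 and, by conrotation, C2 outward at C1, so C1=C10 should be E and C8=C9 should carry C7 cis to C10, the only group forced inward at C1 being hydrogen. Because a β-substituted ynoate is a sluggish acceptor, excess 18, high concentration and heating are used, with the temperature held below the range in which the C1=C10/C4=C5 1,5-diene could undergo Cope rearrangement.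

Step 10
Reactants: 21 prop-2-en-1-yl (1(10)E,4Z,8Z,6R,7R)-6-[(tert-butyldimethylsilyl)oxy]-4,10-dimethyl-7-(propan-2-yl)-8-(pyrrolidin-1-yl)cyclodeca-1(10),4,8-triene-9-carboxylate
Product: 22 prop-2-en-1-yl (1(10)E,4Z,6R,7S)-6-[(tert-butyldimethylsilyl)oxy]-4,10-dimethyl-8-oxo-7-(propan-2-yl)cyclodeca-1(10),4-diene-9-carboxylate (C9 epimers and enol form)
Conditions: AcOH–NaOAc buffer (pH 4.5), THF–H2O, 25–40 °C
Reagents that add atoms: water, O
Why: Hydrolysis of a vinylogous carbamate; protonation at C9, the enamine β-carbon, gives the iminium ion that water converts to the C8 ketone, so C1=C10 stays E and unconjugated, the buffered pH spares the silyl ether, and the configuration at C9 is irrelevant because the carboxyl is removed next.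

Step 11
Reactants: 22 prop-2-en-1-yl (1(10)E,4Z,6R,7S)-6-[(tert-butyldimethylsilyl)oxy]-4,10-dimethyl-8-oxo-7-(propan-2-yl)cyclodeca-1(10),4-diene-9-carboxylate
Product: 24 (1(10)E,4Z,6R,7S)-6-[(tert-butyldimethylsilyl)oxy]germacra-1(10),4-dien-8-one, via beta-keto acid 23 (not isolated)
Conditions: Pd(PPh3)4 (5 mol %), morpholine, THF, 0 °C → rt
Reagents that add atoms: none
Why: Palladium-catalysed deallylation with decarboxylation; zerovalent palladium ionises the allyl ester, morpholine traps the allyl unit, and the β-keto acid 23 should lose CO2 through the six-membered transition state at room temperature, the enol being protonated at C9, so neither heat nor base reaches C7, O6 or the β,γ alkene.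

Step 12
Reactants: 24 (1(10)E,4Z,6R,7S)-6-[(tert-butyldimethylsilyl)oxy]germacra-1(10),4-dien-8-one
Product: 25 (1(10)E,4Z,6R,7S)-6-hydroxygermacra-1(10),4-dien-8-one
Conditions: HF·pyridine, pyridine, THF, 0 °C → rt
Reagents that add atoms: none
Why: Fluoride cleavage of the silyl ether in a pyridine-buffered medium, mild enough to avoid retro-aldol cleavage, dehydration of the β-hydroxy ketone and migration of the C1=C10 alkene; the ether is removed only now so that O6 could not lactonise onto the C9 ester earlier.

Step 13
Reactants: 25 (1(10)E,4Z,6R,7S)-6-hydroxygermacra-1(10),4-dien-8-one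
Product: 26 (1(10)E,4S,5R,6S,7S)-4,5-epoxy-6-hydroxygermacr-1(10)-en-8-one
Conditions: Ti(OiPr)4, t-BuOOH (anhydrous, in decane), 4 Å MS, CH2Cl2, −20 °C; then H2O
Reagents that add atoms: tert-butyl hydroperoxide, CC(C)(C)OO
Why: Titanium alkoxide-templated epoxidation of an allylic alcohol, chemoselective for C4=C5 because C1=C10 has no hydroxyl within reach; allylic strain between C3H2 and the C6 substituents should hold C6–H in the alkene plane so that the peroxide bound at O6 reaches the alkene face on its own side, which is expected to give the threo epoxy alcohol (4S,5R); the titanium template tolerates the wide O–C6–C5=C4 angle this requires, which a vanadium template does not.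

Step 14
Reactants: 26 (1(10)E,4S,5R,6S,7S)-4,5-epoxy-6-hydroxygermacr-1(10)-en-8-one; 27 (2E)-3-phenylprop-2-enal
Product: 29 (1(10)E,4S,5R,6S,7R,8R)-4,5-epoxy-8-hydroxygermacr-1(10)-en-6-yl (2E)-3-phenylprop-2-enoate, via hemiacetal 28 (not isolated)
Conditions: 27 (6 equiv), SmI2 (0.3 equiv), THF, −10 °C
Reagents that add atoms: none
Why: Evans–Tishchenko reduction; the samarium alkoxide of O6 adds to 27 to give hemiacetal 28, whose carbinol hydrogen is delivered to C8 through a samarium-bridged six-membered chair, which should give the 1,3-anti (8R) alcohol and leave the cinnamate on O6 in the same step, so O6 and O8 are told apart without protecting groups and under neutral, cold conditions.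

## Compound list

1 | (4S)-4-benzyl-1,3-oxazolidin-2-one | O=C1N[C@@H](Cc2ccccc2)CO1 | starting material
2 | 3-methylbutanoyl chloride | CC(C)CC(Cl)=O | starting material
3 | (4S)-4-benzyl-3-(3-methylbutanoyl)-1,3-oxazolidin-2-one | CC(C)CC(=O)N1[C@@H](Cc2ccccc2)COC1=O | intermediate
4 | acrolein (prop-2-enal) | C=CC=O | starting material
5 | (4S)-4-benzyl-3-[(1Z)-1-[(dibutylboranyl)oxy]-3-methylbut-1-en-1-yl]-1,3-oxazolidin-2-one (boron enolate) | CC(C)/C=C(\OB(CCCC)CCCC)N1[C@@H](Cc2ccccc2)COC1=O | intermediate (not isolated)
6 | (4S)-4-benzyl-3-[(2S,3R)-3-hydroxy-2-(propan-2-yl)pent-4-enoyl]-1,3-oxazolidin-2-one | C=C[C@@H](O)[C@H](C(C)C)C(=O)N1[C@@H](Cc2ccccc2)COC1=O | intermediate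
7 | (2S,3R)-3-hydroxy-N-methoxy-N-methyl-2-(propan-2-yl)pent-4-enamide | C=C[C@@H](O)[C@H](C(C)C)C(=O)N(C)OC | intermediate
8 | (2S,3R)-3-[(tert-butyldimethylsilyl)oxy]-N-methoxy-N-methyl-2-(propan-2-yl)pent-4-enamide | C=C[C@@H](O[Si](C)(C)C(C)(C)C)[C@H](C(C)C)C(=O)N(C)OC | intermediate
9 | 5-bromo-2-methylpent-1-ene | CC(=C)CCCBr | starting material
10 | (4-methylpent-4-en-1-yl)magnesium bromide | CC(=C)CCC[Mg]Br | intermediate (not isolated)
11 | bromomagnesium (3R,4S)-3-[(tert-butyldimethylsilyl)oxy]-5-[methoxy(methyl)amino]-9-methyl-4-(propan-2-yl)deca-1,9-dien-5-olate (N,O-chelate, C5 epimers) | C=C[C@@H](O[Si](C)(C)C(C)(C)C)[C@H](C(C)C)C(O[Mg]Br)(CCCC(C)=C)N(C)OC | intermediate (not isolated)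
12 | (3R,4S)-3-[(tert-butyldimethylsilyl)oxy]-9-methyl-4-(propan-2-yl)deca-1,9-dien-5-one | C=C[C@@H](O[Si](C)(C)C(C)(C)C)[C@H](C(C)C)C(=O)CCCC(C)=C | intermediate
13 | (2S,3R,4Z)-3-[(tert-butyldimethylsilyl)oxy]-5-methyl-2-(propan-2-yl)cyclooct-4-en-1-one | C/C1=C/[C@@H](O[Si](C)(C)C(C)(C)C)[C@H](C(C)C)C(=O)CCC1 | intermediate
14 | pyrrolidine | C1CCNC1 | starting material
15 | 1-[(1E,5Z,7R,8R)-7-[(tert-butyldimethylsilyl)oxy]-5-methyl-8-(propan-2-yl)cycloocta-1,5-dien-1-yl]pyrrolidine | C/C1=C/[C@@H](O[Si](C)(C)C(C)(C)C)[C@H](C(C)C)/C(N2CCCC2)=C\CC1 | intermediate (key-step precursor)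
16 | but-2-ynoic acid | CC#CC(=O)O | starting material
17 | prop-2-en-1-ol | C=CCO | starting material
18 | prop-2-en-1-yl but-2-ynoate | CC#CC(=O)OCC=C | intermediate
19 | iminium–allenolate zwitterion (C1–C10 formed, C8 as pyrrolidinium ylidene, C1 epimers) | C/C1=C/[C@@H](O[Si](C)(C)C(C)(C)C)[C@H](C(C)C)C(=[N+]2CCCC2)C(CC1)C(C)=C=C([O-])OCC=C | intermediate (not isolated)
20 | prop-2-en-1-yl (4Z,6R,7R)-6-[(tert-butyldimethylsilyl)oxy]-4,10-dimethyl-7-(propan-2-yl)-8-(pyrrolidin-1-yl)bicyclo[6.2.0]deca-4,9-diene-9-carboxylate (cis ring fusion at C1/C8, either face) | C/C1=C/[C@@H](O[Si](C)(C)C(C)(C)C)[C@H](C(C)C)C2(N3CCCC3)C(C(=O)OCC=C)=C(C)C2CC1 | intermediate (not isolated)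
21 | prop-2-en-1-yl (1(10)E,4Z,8Z,6R,7R)-6-[(tert-butyldimethylsilyl)oxy]-4,10-dimethyl-7-(propan-2-yl)-8-(pyrrolidin-1-yl)cyclodeca-1(10),4,8-triene-9-carboxylate (germacrane locants) | C/C1=C/[C@@H](O[Si](C)(C)C(C)(C)C)[C@H](C(C)C)/C(N2CCCC2)=C(C(=O)OCC=C)\C(C)=C\CC1 | intermediate (key-step product)
22 | prop-2-en-1-yl (1(10)E,4Z,6R,7S)-6-[(tert-butyldimethylsilyl)oxy]-4,10-dimethyl-8-oxo-7-(propan-2-yl)cyclodeca-1(10),4-diene-9-carboxylate (germacrane locants, C9 epimers) | C/C1=C/[C@@H](O[Si](C)(C)C(C)(C)C)[C@H](C(C)C)C(=O)C(C(=O)OCC=C)/C(C)=C/CC1 | intermediate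
23 | (1(10)E,4Z,6R,7S)-6-[(tert-butyldimethylsilyl)oxy]-4,10-dimethyl-8-oxo-7-(propan-2-yl)cyclodeca-1(10),4-diene-9-carboxylic acid (germacrane locants, C9 epimers) | C/C1=C/[C@@H](O[Si](C)(C)C(C)(C)C)[C@H](C(C)C)C(=O)C(C(=O)O)/C(C)=C/CC1 | intermediate (not isolated)
24 | (1(10)E,4Z,6R,7S)-6-[(tert-butyldimethylsilyl)oxy]germacra-1(10),4-dien-8-one, that is (3E,7Z,9R,10S)-9-[(tert-butyldimethylsilyl)oxy]-3,7-dimethyl-10-(propan-2-yl)cyclodeca-3,7-dien-1-one | C/C1=C/[C@@H](O[Si](C)(C)C(C)(C)C)[C@H](C(C)C)C(=O)C/C(C)=C/CC1 | intermediate
25 | (1(10)E,4Z,6R,7S)-6-hydroxygermacra-1(10),4-dien-8-one, that is (3E,7Z,9R,10S)-9-hydroxy-3,7-dimethyl-10-(propan-2-yl)cyclodeca-3,7-dien-1-one | C/C1=C/[C@@H](O)[C@H](C(C)C)C(=O)C/C(C)=C/CC1 | intermediate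
26 | (1(10)E,4S,5R,6S,7S)-4,5-epoxy-6-hydroxygermacr-1(10)-en-8-one | C/C1=C\CC[C@]2(C)O[C@@H]2[C@@H](O)[C@H](C(C)C)C(=O)C1 | intermediate
27 | (2E)-3-phenylprop-2-enal (cinnamaldehyde) | O=C/C=C/c1ccccc1 | starting material
28 | O6 hemiacetal of 26 with 27 (samarium-bound, hemiacetal carbon of either configuration) | C/C1=C\CC[C@]2(C)O[C@@H]2[C@@H](OC(O)/C=C/c2ccccc2)[C@H](C(C)C)C(=O)C1 | intermediate (not isolated)
29 | (1(10)E,4S,5R,6S,7R,8R)-4,5-epoxy-8-hydroxygermacr-1(10)-en-6-yl (2E)-3-phenylprop-2-enoate | C/C1=C\CC[C@]2(C)O[C@@H]2[C@@H](OC(=O)/C=C/c2ccccc2)[C@H](C(C)C)[C@H](O)C1 | target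

## Step count and least certain steps

Total step count: 14. Longest linear sequence: 13 steps (steps 1–7 and 9–14); step 8 is a one-step side branch.

Step 9 (key step). The most likely failure is slow conjugate addition of the enamine to the β-methyl ynoate. During prolonged heating the enamine could then equilibrate through C7 (epimerisation, loss of the O6 silanol), or the ynoate could isomerise to the allenoate before cycloaddition. A lesser risk is erosion of the E geometry if part of the cyclobutene opens against the donor preference. The fallback keeps the same two bonds but changes nucleophile and activation, so no amine is needed. It sets out from 13. Kinetic enolisation at C1 (LDA, THF, −78 °C) and trapping with TBSOTf should give the silyl enol ether F1. Activation of 18 with EtAlCl2 (CH2Cl2, −78 → −20 °C) should give the silyloxycyclobutene ester F2 by the known Lewis-acid [2+2] of silyl enol ethers with acetylenic esters. Warming in toluene should open F2 (siloxy donor outward) to the ring-enlarged silyl dienol ether F3, and buffered aqueous acetic acid should cleave the enol silyl ether selectively. The fallback comes back to the route at 22.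

Step 6. Intermolecular metathesis at the unhindered vinyl group may outrun the slow closure onto a 1,1-disubstituted alkene in a strained eight-membered transition state, and ruthenium hydrides may migrate the terminal alkenes. The fallback changes the substrate and the order of events. It sets out from 7. Excess 10 (THF, 0 °C → rt) should give the hydroxy dienone F4, whose free allylic hydroxyl accelerates carbene loading at C5 and removes the bulky silyl group from the reacting terminus. Ring-closing metathesis under the same catalyst should give the hydroxy cyclooctenone F5, and silylation (TBSOTf, 2,6-lutidine) comes back to the route at 13.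

Step 7. Iminium–enamine equilibration toward C7 during condensation would epimerise C7 or expel the C6 silyloxy group. The fallback fixes the regiochemistry by kinetic deprotonation instead of by condensation. It sets out from 13. LDA (THF, −78 °C) followed by PhNTf2 should give the enol triflate F6, and palladium-catalysed C–N coupling with 14 (Pd(OAc)2, BINAP, Cs2CO3, toluene, 80 °C; Buchwald–Hartwig amination of an alkenyl triflate) comes back to the route at 15.

Step 13. Poor facial selectivity is the main concern. If the ring prefers the conformer with the C6–O bond near the alkene plane, oxygen is delivered to the other face and the C4,C5-epimeric epoxide results. The fallback changes the delivery mechanism from a metal-alkoxide template to a hydrogen-bonded peracid, whose transition state matches the wide dihedral angle of the strain-minimised ground state and is known to favour the threo (ring-trans) epoxy alcohol from Z-allylic alcohols. It sets out from 25 (mCPBA, NaHCO3, CH2Cl2, −40 → −20 °C) and comes back to the route at 26. Its cost is competing oxidation of C1=C10, which is why it is not the first choice. No new compound arises.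

Step 14. Trivalent samarium formed in the flask may open the epoxide transannularly, or hydride transfer from an enal-derived hemiacetal may be slow enough for retro-aldol cleavage to intervene. The fallback replaces intramolecular hydride delivery by an external directed reduction and differentiates the two hydroxyls by size. It sets out from 26. Evans–Saksena reduction (Me4NBH(OAc)3, MeCN–AcOH, −30 °C) should give the anti epoxy diol F7. The less hindered O8 (flanked by a CH2) should be silylated selectively (TESCl, imidazole, CH2Cl2, −20 °C) to give the 8-O-triethylsilyl ether F8. Acylation of O6 (cinnamoyl chloride, DMAP, pyridine) should give the silylated cinnamate F9, and HF·pyridine comes back to the route at 29.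

## Further compounds

F1 | step 9 | tert-butyldimethylsilyl enol ether of 13 toward C1 (configuration at C6, C7 as in 13) | C/C1=C/[C@@H](O[Si](C)(C)C(C)(C)C)[C@H](C(C)C)/C(O[Si](C)(C)C(C)(C)C)=C\CC1
F2 | step 9 | prop-2-en-1-yl 6,8-bis[(tert-butyldimethylsilyl)oxy]-4,10-dimethyl-7-(propan-2-yl)bicyclo[6.2.0]deca-4,9-diene-9-carboxylate (cis-fused, C6/C7 as in 13) | C/C1=C/[C@@H](O[Si](C)(C)C(C)(C)C)[C@H](C(C)C)C2(O[Si](C)(C)C(C)(C)C)C(C(=O)OCC=C)=C(C)C2CC1
F3 | step 9 | prop-2-en-1-yl (1(10)E,4Z,8Z)-6,8-bis[(tert-butyldimethylsilyl)oxy]-4,10-dimethyl-7-(propan-2-yl)cyclodeca-1(10),4,8-triene-9-carboxylate (germacrane locants, C6/C7 as in 13) | C/C1=C/[C@@H](O[Si](C)(C)C(C)(C)C)[C@H](C(C)C)/C(O[Si](C)(C)C(C)(C)C)=C(C(=O)OCC=C)\C(C)=C\CC1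
F4 | step 6 | (3R,4S)-3-hydroxy-9-methyl-4-(propan-2-yl)deca-1,9-dien-5-one | C=C[C@@H](O)[C@H](C(C)C)C(=O)CCCC(C)=C
F5 | step 6 | (2S,3R,4Z)-3-hydroxy-5-methyl-2-(propan-2-yl)cyclooct-4-en-1-one | C/C1=C/[C@@H](O)[C@H](C(C)C)C(=O)CCC1
F6 | step 7 | (1E,5Z,7R,8S)-7-[(tert-butyldimethylsilyl)oxy]-5-methyl-8-(propan-2-yl)cycloocta-1,5-dien-1-yl trifluoromethanesulfonate | C/C1=C/[C@@H](O[Si](C)(C)C(C)(C)C)[C@H](C(C)C)/C(OS(=O)(=O)C(F)(F)F)=C\CC1
F0 | step 13 | none | none
F7 | step 14 | (1(10)E,4S,5R,6S,7R,8R)-4,5-epoxygermacr-1(10)-ene-6,8-diol | C/C1=C\CC[C@]2(C)O[C@@H]2[C@@H](O)[C@H](C(C)C)[C@H](O)C1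
F8 | step 14 | 8-O-triethylsilyl ether of F7 (O6 free) | C/C1=C\CC[C@]2(C)O[C@@H]2[C@@H](O)[C@H](C(C)C)[C@H](O[Si](CC)(CC)CC)C1
F9 | step 14 | 8-O-triethylsilyl ether of 29 | C/C1=C\CC[C@]2(C)O[C@@H]2[C@@H](OC(=O)/C=C/c2ccccc2)[C@H](C(C)C)[C@H](O[Si](CC)(CC)CC)C1
A1 | alternative 1 | (5R,6R)-5-[(tert-butyldimethylsilyl)oxy]-3-methyl-6-(propan-2-yl)cyclohex-2-en-1-one | CC1=CC(=O)[C@H](C(C)C)[C@H](O[Si](C)(C)C(C)(C)C)C1
A2 | alternative 1 | methyl cyclobut-1-ene-1-carboxylate | COC(=O)C1=CCC1
A3 | alternative 1 | cis-anti-cis tricyclic photoadduct (six-membered ketone fused to a bicyclo[2.2.0]hexane, ester on the future C4) | C[C@@]12C[C@@H](O[Si](C)(C)C(C)(C)C)[C@@H](C(C)C)C(=O)[C@@H]1[C@@]1(C(=O)OC)CC[C@@H]21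
A4 | alternative 1 | methyl 8-[(tert-butyldimethylsilyl)oxy]-10-methyl-6-oxo-7-(propan-2-yl)cyclodeca-1(10),4-diene-4-carboxylate (germacrane locants; C1=C10 E, C3 and C6 trans on C4=C5, as from stereoretentive cleavage) | C/C1=C\CC/C(C(=O)OC)=C/C(=O)[C@H](C(C)C)[C@H](O[Si](C)(C)C(C)(C)C)C1
A5 | alternative 2 | (2S,3S)-3-[(3E)-7-bromo-4,8-dimethyl-6-oxonon-3-en-1-yl]-3-methyloxirane-2-carbaldehyde (either configuration at the bromide carbon) | CC(C)C(Br)C(=O)C/C(C)=C/CC[C@]1(C)O[C@@H]1C=O
A6 | alternative 2 | (1(10)E,4S,5R,6S,7S)-4,5-epoxy-6-hydroxygermacr-1(10)-en-8-one (identical with 26) | C/C1=C\CC[C@]2(C)O[C@@H]2[C@@H](O)[C@H](C(C)C)C(=O)C1
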